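The vessel is stirred, and the starting material runs in over 2.0 min onto the free catalyst; target forms there and then passes on.

| flask | starting material | free catalyst | remark | time |
|---|---|---|---|---|
| north-west | 14 mM (fed, over 2.0 min) | 0.39 mM | run made earlier; the fed solution adds 0.50 times the starting volume |  |
| south-west | 21 mM (fed, over 2.0 min) | 0.39 mM | run made earlier; the fed solution adds 0.50 times the starting volume |  |
| south-east | 28 mM (fed, over 2.0 min) | 0.20 mM | run made earlier; the fed solution adds 0.50 times the starting volume |  |
| flask | 28 mM (fed, over 2.0 min) | 0.39 mM | the fed solution adds 0.50 times the starting volume | 3.0 h |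

| run | time / h | target / % |
|---|---|---|
| north-west | 0.0222 | 25 |
| north-west | 0.0500 | 40 |
| north-west | 0.100 | 11 |
| north-west | 0.250 | 2 |
| north-west | 0.500 | 0 |
| north-west | 1.00 | 0 |
| north-west | 2.50 | 0 |
| south-west | 0.0222 | 25 |
| south-west | 0.0500 | 35 |
| south-west | 0.100 | 12 |
| south-west | 0.250 | 0 |
| south-west | 0.500 | 0 |
| south-west | 1.00 | 3 |
| south-west | 2.50 | 0 |
| south-east | 0.0222 | 12 |
| south-east | 0.0833 | 22 |
| south-east | 0.250 | 0 |
| south-east | 0.833 | 5 |
| south-east | 2.50 | 0 |

(each reading ± 2 percentage points)

- charges are per starting volume, the dose included; the dosed solution carries all of it
- percentages count the whole charge, also what has not yet gone in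

* the best time, 3.0 h at the latest, for target, in min
* the amount of target, in percent of the starting material charged, at that time

I read the target as the middle of two pseudo-first-order steps in a row and integrate them, leaving the feed out. The peak share then comes to κ raised to 1/(1−κ). The south-east run has the charge of this flask, so I start there. Its highest reading, 22%, taken as its peak, gives κ = 0.411, the race number: constant of formation over constant of loss. The south-east run has half the catalyst of the north-west run and its first reading is half of that run's, but its charge is twice as large, so two settings differ between them. The north-west and south-west runs differ in charge, yet their first readings are 25% and 25%, so I assume, with no run at equal charge to test it, that κ scales with c(free catalyst). For this flask that gives κ = 0.800 and a peak of 32.8%, near 3 min, where the north-west readings stand highest.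

The forecast says 41% at 2.5 min, holding that “concentration has little effect”.

The flask gives 33.9% at 2.79 min, which is 7.1 percentage points below the forecast.

    starting material + free catalyst ⇌ catalyst intermediate A (K = 95.0 M⁻¹, k = 3400 M⁻¹ s⁻¹)
    catalyst intermediate A ⇌ catalyst intermediate B (K = 2.30, k = 0.860 s⁻¹)
    catalyst intermediate B → free catalyst + target (k = 41.0 s⁻¹)
    target → over-reaction product (k = 0.0100 s⁻¹)
    free catalyst + target → spent catalyst (k = 0.570 M⁻¹ s⁻¹)

In this flask at 0.0350 h, target goes to over-reaction product 140 times as fast as to spent catalyst, and that step alone has a half-life of 1.2 min, shorter than the 2.08 min at the midpoint of the turnover of starting material with free catalyst. At the best time this flask holds 33.9% target beside 32.9% over-reaction product. The neighbour flask with 0.23 mM free catalyst has κ = 0.472, which reckons to 24.1%, and it gives 25.2%.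

Readings and results are simulated for substances that don't exist; the scatter is artificial.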